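Ring A is numbered C1 (styryl), C2 (prenyl), C3 (OMe), C4 (prenyl), C5 (OH), C6 (H). The key step is possible because C2-C3-C4 with both prenyl groups is a symmetrical ketone (1,3-diprenylacetone) and C5-C6 is a malonate unit whose second ester can sit on C6.
Retrosynthetic cuts, in order: a carboxyl is put back on C6 and the O-methyl bond at C3 is cut. Ring A is reduced to a cyclohexane-1,3-dione and opened at C1-C6 and C4-C5. The chain is then cut at C1=C2 and at one ring-carbon-to-prenyl bond.
Forward: prenylation of 6-methylhept-5-en-2-one, aldol condensation with (E)-cinnamaldehyde, then a malonate Michael-Dieckmann annulation that closes the only ring to be built.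
Ring A is aromatised afterwards by selenoxide elimination across C1-C6, which spares the olefins. The C6 ester then distinguishes the two phenols for mono-methylation and finally leaves as CO2.
The target has no stereocentre. Its one stereoelement, the E styryl double bond, comes in with cinnamaldehyde and is never touched, and the sp3 ring centres of the intermediates vanish on aromatisation.

Key step: step 4

Remark: C1-C6 always mean the ring A numbering above, not the locants inside systematic names; conjugate bases of numbered compounds carry no number of their own; 10-12 are drawn as keto tautomers although they should be largely enolised.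

Step 1
Reactants: 1 6-methylhept-5-en-2-one; 2 prenyl bromide (1-bromo-3-methylbut-2-ene)
Product: 3 2,10-dimethylundeca-2,9-dien-6-one
Conditions: LiN(iPr)2 (1.05 equiv), THF, -78 °C, slow addition of 1; then 2, DMPU, -78 → 0 °C
Reagents that add atoms: none
Why: Kinetic enolate alkylation: the hindered lithium amide removes a proton from the unhindered methyl group at -78 °C, and the enolate displaces bromide at the primary carbon of the reactive allylic halide (SN2), which makes the two arms of the ketone identical.

Step 2
Reactants: 3 2,10-dimethylundeca-2,9-dien-6-one; 4 (E)-cinnamaldehyde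
Product: 5 (1E)-3-hydroxy-9-methyl-4-(3-methylbut-2-enyl)-1-phenyldeca-1,8-dien-5-one (syn/anti mixture)
Conditions: LiN(iPr)2, THF, -78 °C; then 4, -78 °C; aq NH4Cl
Reagents that add atoms: none
Why: Directed aldol addition: the symmetry of 3 allows only one enolate regioisomer, the preformed lithium enolate adds 1,2 to the enal at low temperature, and the two new stereocentres (carbinol and α carbon) form without control, which is harmless because both become sp2 in step 3.

Step 3
Reactants: 5 (1E)-3-hydroxy-9-methyl-4-(3-methylbut-2-enyl)-1-phenyldeca-1,8-dien-5-one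
Product: 7 (1E,3E)-9-methyl-4-(3-methylbut-2-enyl)-1-phenyldeca-1,3,8-trien-5-one, via allylic mesylate 6 (not isolated)
Conditions: MsCl, Et3N, CH2Cl2, 0 °C; then DBU, 0 °C → rt
Reagents that add atoms: methanesulfonyl chloride, CS(=O)(=O)Cl (its atoms stay in 6 only and leave again before 7)
Why: Mesylation followed by base-induced E1cB elimination gives the fully conjugated dienone with the less strained 3E geometry (styryl arm anti to the acyl group), and any allylic chloride formed by ionisation of 6 would be converted to the same dienone by DBU.

Step 4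
Reactants: 7 (1E,3E)-9-methyl-4-(3-methylbut-2-enyl)-1-phenyldeca-1,3,8-trien-5-one; 8 dimethyl malonate
Product: 10 methyl 2,4-dioxo-3,5-bis(3-methylbut-2-enyl)-6-[(E)-2-phenylethenyl]cyclohexane-1-carboxylate (mixture of ring diastereomers), via acyclic Michael adduct 9 (not isolated)
Conditions: 8 (1.3 equiv), NaOMe (1.3 equiv), MeOH, reflux, N2; then cold 1 M HCl to pH 3
Reagents that add atoms: none
Why: Methoxide generates sodium dimethyl malonate, which adds reversibly to the β carbon C1 of the dienone (Michael addition, bond C1-C6); proton exchange in methanol then moves the enolate of 9 from C2 to C4, and this carbon is acylated by one malonate ester with expulsion of methoxide (Dieckmann condensation, bond C4-C5). The closest known reaction type is the malonate-enone annulation to 2-carbomethoxycyclohexane-1,3-diones that underlies olivetolate-type resorcylate syntheses and also works on cinnamylideneacetone. Ring A closes in the favoured 6-(enolendo)-exo-trig mode, whereas the C2 enolate could only reach a four-membered ring. No reagent controls the four sp3 centres C1, C2, C4 and C6: C2, C4 and C6 lie next to carbonyl groups and should equilibrate relative to C1 under thermodynamic control, and all four are flattened in steps 5 and 6. The selectivity needed is 1,4- over 1,6-addition, and the substrate secures it because both additions are reversible while only the 1,4-adduct holds an ester within six-ring distance of an enolisable carbon (the 1,6-adduct would need an eight-membered ring). Since C4 keeps one hydrogen, 10 is deprotonated at once to its vinylogous carboxylate, which removes it from all equilibria until the acidic quench.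

Step 5
Reactants: 10 methyl 2,4-dioxo-3,5-bis(3-methylbut-2-enyl)-6-[(E)-2-phenylethenyl]cyclohexane-1-carboxylate
Product: 11 methyl 2,4-dioxo-3,5-bis(3-methylbut-2-enyl)-6-[(E)-2-phenylethenyl]-1-(phenylselanyl)cyclohexane-1-carboxylate (racemic, PhSe trans to styryl)
Conditions: LiN(iPr)2 (2.3 equiv), THF-DMPU, -78 → -20 °C; PhSeBr (1.05 equiv), -78 °C; cold 0.5 M HCl to pH 3-4
Reagents that add atoms: benzeneselenenyl bromide, Br[Se]c1ccccc1
Why: α-Selenenylation of an enolate dianion: the first equivalent of base ionises the dione and the second forms the ester-stabilised C6 carbanion, and this last-formed, most basic site captures selenium at -78 °C faster than PhSeBr can add to the olefins, with approach anti to the C1 styryl group setting the transient quaternary centre so that selenium is syn to C1-H.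

Step 6
Reactants: 11 methyl 2,4-dioxo-3,5-bis(3-methylbut-2-enyl)-6-[(E)-2-phenylethenyl]-1-(phenylselanyl)cyclohexane-1-carboxylate
Product: 13 methyl 2,4-dihydroxy-3,5-bis(3-methylbut-2-enyl)-6-[(E)-2-phenylethenyl]benzoate, via C6 selenoxide 12 (not isolated)
Conditions: mCPBA (1.0 equiv), CH2Cl2, -78 °C; then Et3N, -78 °C → rt
Reagents that add atoms: 3-chloroperbenzoic acid, OOC(=O)c1cccc(Cl)c1 (one oxygen, held in 12 only and lost with the selenium)
Why: Selenoxide syn elimination: selenium is oxidised far faster than a trisubstituted olefin at -78 °C, C1-H is the only β hydrogen within reach of the selenoxide, the C1=C6 enedione formed is a tautomer of the resorcylate and should enolise at once, and the amine buffer keeps the selenenic acid from adding to the prenyl groups.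

Step 7
Reactants: 13 methyl 2,4-dihydroxy-3,5-bis(3-methylbut-2-enyl)-6-[(E)-2-phenylethenyl]benzoate
Product: 14 methyl 2-hydroxy-4-methoxy-3,5-bis(3-methylbut-2-enyl)-6-[(E)-2-phenylethenyl]benzoate
Conditions: MeI (1.1 equiv), K2CO3 (1.1 equiv), acetone, rt → 40 °C
Reagents that add atoms: iodomethane, CI
Why: Williamson ether synthesis on a 2,4-dihydroxybenzoate: the C5 hydroxyl is tied up in a hydrogen bond to the ester carbonyl, so one equivalent of weak base ionises only the more acidic C3 hydroxyl para to the ester, and the small electrophile reaches it despite the two flanking prenyl groups.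

Step 8
Reactants: 14 methyl 2-hydroxy-4-methoxy-3,5-bis(3-methylbut-2-enyl)-6-[(E)-2-phenylethenyl]benzoate
Product: 15 2-hydroxy-4-methoxy-3,5-bis(3-methylbut-2-enyl)-6-[(E)-2-phenylethenyl]benzoic acid
Conditions: KOH (excess), EtOH-H2O, reflux, N2; then cold 1 M HCl to pH 3-4, 0 °C
Reagents that add atoms: potassium hydroxide, [K+].[OH-]
Why: Saponification of a di-ortho-substituted salicylate needs hot concentrated hydroxide, to which prenyl, styryl and aryl methyl ether groups are inert, and the cold, mild acidification avoids acid-induced chroman formation from the ortho-prenylphenol.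

Step 9
Reactants: 15 2-hydroxy-4-methoxy-3,5-bis(3-methylbut-2-enyl)-6-[(E)-2-phenylethenyl]benzoic acid
Product: 16 chiricanine C, 3-methoxy-2,4-bis(3-methylbut-2-enyl)-5-[(E)-2-phenylethenyl]phenol
Conditions: DMF, 130 °C, N2, dark
Reagents that add atoms: none
Why: Thermal protodecarboxylation of an electron-rich salicylic acid: proton transfer to the ipso carbon C6 gives a β-keto-acid-like tautomer that loses CO2, helped by the ortho hydroxyl, the para methoxy group and relief of ortho crowding, and the neutral acid-free medium leaves the prenyl groups and the E olefin unchanged.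

Compound list
1 | 6-methylhept-5-en-2-one | CC(=O)CCC=C(C)C | starting material
2 | prenyl bromide (1-bromo-3-methylbut-2-ene) | CC(C)=CCBr | starting material
3 | 2,10-dimethylundeca-2,9-dien-6-one | CC(C)=CCCC(=O)CCC=C(C)C | intermediate
4 | (E)-cinnamaldehyde | O=C/C=C/c1ccccc1 | starting material
5 | (1E)-3-hydroxy-9-methyl-4-(3-methylbut-2-enyl)-1-phenyldeca-1,8-dien-5-one, syn/anti mixture | CC(C)=CCCC(=O)C(CC=C(C)C)C(O)/C=C/c1ccccc1 | intermediate
6 | methanesulfonate of 5, formed and consumed in situ | CC(C)=CCCC(=O)C(CC=C(C)C)C(OS(C)(=O)=O)/C=C/c1ccccc1 | intermediate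
7 | (1E,3E)-9-methyl-4-(3-methylbut-2-enyl)-1-phenyldeca-1,3,8-trien-5-one | O=C(CCC=C(C)C)/C(CC=C(C)C)=C/C=C/c1ccccc1 | intermediate
8 | dimethyl malonate | COC(=O)CC(=O)OC | starting material
9 | dimethyl 2-[(1E)-9-methyl-4-(3-methylbut-2-enyl)-5-oxo-1-phenyldeca-1,8-dien-3-yl]propanedioate, formed and consumed in situ | COC(=O)C(C(=O)OC)C(/C=C/c1ccccc1)C(CC=C(C)C)C(=O)CCC=C(C)C | intermediate
10 | methyl 2,4-dioxo-3,5-bis(3-methylbut-2-enyl)-6-[(E)-2-phenylethenyl]cyclohexane-1-carboxylate, ring centres undefined (epimer mixture) | COC(=O)C1C(=O)C(CC=C(C)C)C(=O)C(CC=C(C)C)C1/C=C/c1ccccc1 | intermediate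
11 | methyl 2,4-dioxo-3,5-bis(3-methylbut-2-enyl)-6-[(E)-2-phenylethenyl]-1-(phenylselanyl)cyclohexane-1-carboxylate, racemic, PhSe trans to styryl (relative), other ring centres undefined | COC(=O)[C@]1([Se]c2ccccc2)C(=O)C(CC=C(C)C)C(=O)C(CC=C(C)C)[C@@H]1/C=C/c1ccccc1 | intermediate
12 | methyl 1-(benzeneseleninyl)-2,4-dioxo-3,5-bis(3-methylbut-2-enyl)-6-[(E)-2-phenylethenyl]cyclohexane-1-carboxylate, racemic, same relative configuration as 11, selenium centre undefined, formed and consumed in situ | COC(=O)[C@]1([Se](=O)c2ccccc2)C(=O)C(CC=C(C)C)C(=O)C(CC=C(C)C)[C@@H]1/C=C/c1ccccc1 | intermediate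
13 | methyl 2,4-dihydroxy-3,5-bis(3-methylbut-2-enyl)-6-[(E)-2-phenylethenyl]benzoate | COC(=O)c1c(O)c(CC=C(C)C)c(O)c(CC=C(C)C)c1/C=C/c1ccccc1 | intermediate
14 | methyl 2-hydroxy-4-methoxy-3,5-bis(3-methylbut-2-enyl)-6-[(E)-2-phenylethenyl]benzoate | COC(=O)c1c(O)c(CC=C(C)C)c(OC)c(CC=C(C)C)c1/C=C/c1ccccc1 | intermediate
15 | 2-hydroxy-4-methoxy-3,5-bis(3-methylbut-2-enyl)-6-[(E)-2-phenylethenyl]benzoic acid | OC(=O)c1c(O)c(CC=C(C)C)c(OC)c(CC=C(C)C)c1/C=C/c1ccccc1 | intermediate
16 | chiricanine C, 3-methoxy-2,4-bis(3-methylbut-2-enyl)-5-[(E)-2-phenylethenyl]phenol | COc1c(CC=C(C)C)c(O)cc(/C=C/c2ccccc2)c1CC=C(C)C | target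

Total step count: 9. Longest linear sequence: 9 steps (1 to 16); 2, 4 and 8 are purchased.

Steps most likely to fail

Risk 1, step 4. Conjugate addition to an α-branched, trisubstituted dienone may lie so far towards the reactants that ring closure cannot drain it, while malonate is lost to 1,6-addition or the dienone oligomerises. The fallback sets out from 3 (with 4 and 8), bypasses 5-7 and comes back at 9. Knoevenagel condensation of 4 with 8 (piperidine, AcOH, toluene, water separator) should give dimethyl 2-[(E)-3-phenylprop-2-enylidene]propanedioate F1, a doubly activated acceptor without α-branching. The lithium enolate of 3 (LiN(iPr)2, THF, -78 °C) should add to its β carbon, so the Michael bond made is C1-C2 instead of C1-C6, and 9 is isolated. NaOMe in MeOH then closes C4-C5 as before to give 10.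

Risk 2, step 5. Incomplete dianion formation would direct selenium to C4 of the dione enolate, from where elimination can only run into the prenyl chain. Electrophilic selenium might also add to the prenyl double bonds. The fallback sets out from 10 and comes back at 13, replacing steps 5 and 6 by hydride abstraction from a silylated diene instead of a syn elimination. Me3SiOTf and Et3N (CH2Cl2, 0 °C) should give methyl 3,5-bis(3-methylbut-2-enyl)-6-[(E)-2-phenylethenyl]-2,4-bis(trimethylsilyloxy)cyclohexa-1,3-diene-1-carboxylate F2. One equivalent of DDQ (2,6-lutidine, CH2Cl2, 0 °C) should remove the doubly allylic C1 hydrogen as hydride and then the C2 proton, giving methyl 3,5-bis(3-methylbut-2-enyl)-6-[(E)-2-phenylethenyl]-2,4-bis(trimethylsilyloxy)benzoate F3. Its silylated oxygens cannot enter the chromene-forming oxidation of free ortho-prenylphenols. K2CO3 in MeOH then releases 13.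

Risk 3, step 1. Proton exchange between the kinetic enolate and the product ketone during alkylation would scramble the enolate position and cause multiple alkylation. The fallback sets out from 2 and comes back at 3, using a doubly activated acetone equivalent instead of a kinetic enolate. Commercial dimethyl 3-oxopentanedioate (COC(=O)CC(=O)CC(=O)OC) is alkylated once at each activated methylene with two equivalents of 2 (K2CO3, acetone, reflux) to give dimethyl 2,4-bis(3-methylbut-2-enyl)-3-oxopentanedioate F4. Saponification (NaOH, aq MeOH, rt) gives 2,4-bis(3-methylbut-2-enyl)-3-oxopentanedioic acid F5. On acidification to pH 4-5 and gentle warming this should lose both carboxyl groups and deliver 3.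

Further compounds
F1 | step 4 | dimethyl 2-[(E)-3-phenylprop-2-enylidene]propanedioate | COC(=O)C(C(=O)OC)=C/C=C/c1ccccc1
F2 | step 5 | methyl 3,5-bis(3-methylbut-2-enyl)-6-[(E)-2-phenylethenyl]-2,4-bis(trimethylsilyloxy)cyclohexa-1,3-diene-1-carboxylate | COC(=O)C1=C(O[Si](C)(C)C)C(CC=C(C)C)=C(O[Si](C)(C)C)C(CC=C(C)C)C1/C=C/c1ccccc1
F3 | step 5 | methyl 3,5-bis(3-methylbut-2-enyl)-6-[(E)-2-phenylethenyl]-2,4-bis(trimethylsilyloxy)benzoate | COC(=O)c1c(O[Si](C)(C)C)c(CC=C(C)C)c(O[Si](C)(C)C)c(CC=C(C)C)c1/C=C/c1ccccc1
F4 | step 1 | dimethyl 2,4-bis(3-methylbut-2-enyl)-3-oxopentanedioate | COC(=O)C(CC=C(C)C)C(=O)C(CC=C(C)C)C(=O)OC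
F5 | step 1 | 2,4-bis(3-methylbut-2-enyl)-3-oxopentanedioic acid | OC(=O)C(CC=C(C)C)C(=O)C(CC=C(C)C)C(=O)O
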